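The readings were generated by integration with made-up constants, noise included.

If reagent meeting catalyst intermediate A were the one step that counted, the rate of making left-handed product would follow reagent and free catalyst charged, order one in each. The reagent part is my guess, since no earlier run changes that charge.

| flask | left-handed substrate | right-handed substrate | reagent | free catalyst | remark |
|---|---|---|---|---|---|
| maple | 0.020 M | 0.020 M | 0.030 M | 0.50 mM | the very flask that is asked about, followed so far |
| ash | 0.020 M | 0.020 M | 0.030 M | 0.75 mM | run made earlier |
| flask | 0.020 M | 0.020 M | 0.0300 M | 0.50 mM |  |

maple run (percent of the left-handed substrate and right-handed substrate together charged)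

| time / h | left-handed product / % | left-handed substrate / % |
|---|---|---|
| 6.00 | 17 | 30 |
| 12.0 | 31 | 20 |
| 15.0 | 33 | 17 |
| 25.0 | 40 | 8 |
| 30.0 | 42 | 8 |

ash run (percent of the left-handed substrate and right-handed substrate together charged)

| time / d | left-handed product / % | left-handed substrate / % |
|---|---|---|
| 0.250 | 24 | 27 |
| 0.833 | 42 | 7 |
| 1.25 | 45 | 3 |
| 2.00 | 49 | 0 |
| 3.00 | 51 | 0 |

(each reading ± 1.5 percentage points)

1. apparent order in free catalyst when 20 % of the left-handed substrate and right-handed substrate together are converted (percent change of the rate of making left-handed product for one percent more free catalyst charged)
2. apparent order in reagent when 20 % of the left-handed substrate and right-handed substrate together are converted (percent change of the rate of making left-handed product for one percent more reagent charged)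
3. factor on the rate of making left-handed product when 20 % of the left-handed substrate and right-handed substrate together are converted if free catalyst is charged twice over

- free catalyst is single-handed; left-handed substrate and right-handed substrate are mirror images of each other, charged as a racemate, each of them at the stated concentration
- what was read earlier has a scatter of 1.5 percentage points, one standard deviation
- steps under discussion: free catalyst + left-handed substrate <-> catalyst intermediate A; free catalyst + right-handed substrate <-> catalyst intermediate B; reagent + catalyst intermediate A -> free catalyst + left-handed product; reagent + catalyst intermediate B -> free catalyst + right-handed product; 2 free catalyst <-> resting dimer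
- no earlier run changes the charge of reagent; that part of a forecast is a guess

Next I add the end state. The two substrates together stand at 0.0400 M against 0.0300 M of reagent, so reagent is the limiting reagent and conversion stops at 75.0 %. The orders are asked at a fixed conversion, 20 %, and reaching it costs 8.00 mM of reagent whatever the charge. More reagent charged therefore raises what is left by a larger percentage than the charge. I call reagent charged over reagent left at that conversion the lever, and here it is 1.36. With other amounts held at that conversion, the lever multiplies the step's reagent order, so I commit to about 1.36.

Then I add the resting dimer, which can pull the catalyst order below one. Free catalyst is returned in each round, so it has no lever. Maple and ash, read at the same time, give 17 % and 24 % of left-handed product. As a reading, with scatter 1.5 percentage points on each, that is an order of 0.850, and a factor of 1.80 on charging catalyst twice over.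

The forecast says 0.7, 0.2 and 1.6, holding that “binding is mostly rate-limiting and the reagent order is small”. It parts from my reckoning mainly on reagent.

    free catalyst + left-handed substrate ⇌ catalyst intermediate A (K = 70.5 M⁻¹, k = 3750 M⁻¹ h⁻¹)
    free catalyst + right-handed substrate ⇌ catalyst intermediate B (K = 11.7 M⁻¹, k = 1050 M⁻¹ h⁻¹)
    reagent + catalyst intermediate A → free catalyst + left-handed product (k = 233 M⁻¹ h⁻¹)
    reagent + catalyst intermediate B → free catalyst + right-handed product (k = 98.3 M⁻¹ h⁻¹)
    2 free catalyst ⇌ resting dimer (K = 500 M⁻¹, k = 52.4 M⁻¹ h⁻¹)

The flask gives 1.0 in free catalyst, 1.3 in reagent and a factor of 2.02. The reagent step runs at 170 d⁻¹ per catalyst intermediate A, less than the 1800 d⁻¹ per free catalyst of the step forming it, each with charged amounts. At 0.300 d the two products put this flask's lever at 1.47. The ash run at 3.00 d has no reading of right-handed product, so its left-handed product, read at 51 %, gives a lower bound on the lever there, a reading of 3.13.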